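**Retrosynthetic overview**

1. Feature: numbered as bicyclo[3.3.1]nonan-9-one (C1 hydroxylated bridgehead, C3 C–N, C5 CH bridgehead, C7–C8 epoxide, C9 ketone; ring A = C1–C2–C3–C4–C5–C9, ring B = C1–C8–C7–C6–C5–C9), the C1(OH)–C9(=O) ketol links two carbons that face each other 1,5 across the C1–C8 perimeter, so one transannular C1–C9 bond makes both six-membered rings.
2. Ring order: the eight-membered ring first (ring-closing metathesis, C7=C8), then rings A and B together by a carbene-catalysed transannular crossed benzoin of an all-cis 5-formylcyclooct-7-en-1-one (acyl anion at C9, acceptor C1=O).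
3. End game: fluoride frees the C3 amine and the hydroxyls, the amine is acylated with (E)-7-oxododec-2-enoic acid (from δ-decalactone), and C7=C8 is epoxidised last under direction by C6–OH and C1–OH; on the bicycle the needed exo face is the open one, whereas on the all-cis cyclooctenone a peroxide could not be relied on to enter cis to the C6 substituent.
4. Acyclic stereocentres: C3 from O-benzyl-L-homoserine (L-aspartate series), C4 by Felkin–Anh acetate aldol, C5 together with C9 by Fráter–Seebach hydroxymethylation (C9 anti to O4; an aldol through C5 of a 3-hydroxypent-4-enoate dianion would set C5 against C6 the wrong way), C6 by 1,3-syn reduction of a vinyl ketone; the resulting 3,4-anti, 4,5-anti, 5,6-anti chain folds to the all-cis ring.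
5. Functional-group plan: C1 reaches the ketone level through a γ-lactone with O4 and a Weinreb amide, which also tells the two primary carbinols apart; C9 travels as a primary silyl ether and is oxidised just before ring closure.

Key step: step 18

Remark: C1–C9 in the Why lines are the skeleton locants defined above; aldehydes 22 and 23 are drawn open-chain although they are expected to rest partly as the cyclic N-Teoc hemiaminal formed with the C3 carbamate N–H, a ring–chain tautomer that returns the aldehyde under the basic conditions of step 18 (TBS = tert-butyldimethylsilyl, Teoc = 2-(trimethylsilyl)ethoxycarbonyl).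

**Route**

Step 1
Reactants: 1 O-benzyl-L-homoserine
Product: 2 benzyl (S)-4-(benzyloxy)-2-(dibenzylamino)butanoate
Conditions: BnBr, K2CO3, EtOH–H2O, reflux
Reagents that add atoms: benzyl bromide, BrCc1ccccc1
Why: Threefold SN2 benzylation (amine twice, carboxylate once) should leave the α-stereocentre untouched and installs the dibenzylamino group that later enforces non-chelation control.

Step 2
Reactants: 2 benzyl (S)-4-(benzyloxy)-2-(dibenzylamino)butanoate
Product: 3 (S)-4-(benzyloxy)-2-(dibenzylamino)butan-1-ol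
Conditions: LiAlH4, THF, 0 °C
Reagents that add atoms: none
Why: LiAlH4 ester reduction should give the primary alcohol while the tertiary amine and the benzyl ether stay inert.

Step 3
Reactants: 3 (S)-4-(benzyloxy)-2-(dibenzylamino)butan-1-ol
Product: 4 (S)-4-(benzyloxy)-2-(dibenzylamino)butanal
Conditions: (COCl)2, DMSO, CH2Cl2, −78 °C; Et3N; used crude
Reagents that add atoms: none
Why: Swern oxidation should give the N,N-dibenzyl α-amino aldehyde, a class that holds its configuration when made cold and used crude.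

Step 4
Reactants: 4 (S)-4-(benzyloxy)-2-(dibenzylamino)butanal; 5 methyl acetate
Product: 7 methyl (3R,4S)-6-(benzyloxy)-4-(dibenzylamino)-3-hydroxyhexanoate, via lithium enolate 6 (not isolated)
Conditions: 5, LiN(iPr)2, THF, −78 °C; then 4; aq. NH4Cl
Reagents that add atoms: none
Why: Aldol addition of the lithium ester enolate should follow the Felkin–Anh (non-chelation) model, the dibenzylamino group lying anti to the incoming enolate, which sets C4 with the 3,4-anti relationship.

Step 5
Reactants: 7 methyl (3R,4S)-6-(benzyloxy)-4-(dibenzylamino)-3-hydroxyhexanoate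
Product: 9 methyl (2S,3R,4S)-6-(benzyloxy)-4-(dibenzylamino)-3-hydroxy-2-(hydroxymethyl)hexanoate, via dilithio dianion 8 (not isolated)
Conditions: LiN(iPr)2 (2.3 equiv), THF, −78 → −20 °C; CH2O (monomeric gas), −78 °C
Reagents that add atoms: formaldehyde, C=O
Why: Fráter–Seebach reaction: the lithium-bridged alkoxide enolate should take up formaldehyde on the face of the six-membered chelate opposite to its C4 substituent, which sets C5 (C9 anti to O4) and brings in C9.

Step 6
Reactants: 9 methyl (2S,3R,4S)-6-(benzyloxy)-4-(dibenzylamino)-3-hydroxy-2-(hydroxymethyl)hexanoate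
Product: 10 methyl (2S,3R,4S)-6-(benzyloxy)-2-[(TBS-oxy)methyl]-4-(dibenzylamino)-3-hydroxyhexanoate
Conditions: TBSCl, imidazole, CH2Cl2, 0 °C
Reagents that add atoms: tert-butyldimethylsilyl chloride, CC(C)(C)[Si](C)(C)Cl
Why: Silylation with TBSCl/imidazole should pick the primary C9 hydroxyl over the hindered secondary C4 hydroxyl, which has to stay free to direct step 10.

Step 7
Reactants: 10 methyl (2S,3R,4S)-6-(benzyloxy)-2-[(TBS-oxy)methyl]-4-(dibenzylamino)-3-hydroxyhexanoate
Product: 11 (2S,3R,4S)-6-(benzyloxy)-2-[(TBS-oxy)methyl]-4-(dibenzylamino)-3-hydroxy-N-methoxy-N-methylhexanamide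
Conditions: MeNHOMe·HCl, iPrMgCl, THF, −20 → 0 °C
Reagents that add atoms: N,O-dimethylhydroxylamine hydrochloride, CNOC.Cl
Why: Weinreb amide synthesis: aminolysis of the methyl ester by ClMgN(OMe)Me at low temperature should proceed without retro-aldol or epimerisation at C5 because the magnesium aldolate is stable under these conditions.

Step 8
Reactants: 11 (2S,3R,4S)-6-(benzyloxy)-2-[(TBS-oxy)methyl]-4-(dibenzylamino)-3-hydroxy-N-methoxy-N-methylhexanamide
Product: 13 (2S,3R,4S)-2-[(TBS-oxy)methyl]-3,6-dihydroxy-N-methoxy-N-methyl-4-(Teoc-amino)hexanamide, via free amine 12 (not isolated)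
Conditions: H2 (1 atm), Pd(OH)2/C, Teoc-OSu, EtOH–EtOAc, rt
Reagents that add atoms: N-[2-(trimethylsilyl)ethoxycarbonyloxy]succinimide (Teoc-OSu), C[Si](C)(C)CCOC(=O)ON1C(=O)CCC1=O
Why: Hydrogenolysis should cleave both N-benzyl groups and the O-benzyl ether while no alkene is yet present, and carbamoylation by Teoc-OSu in the same flask should trap amine 12 before it can lactamise onto the Weinreb amide.

Step 9
Reactants: 13 (2S,3R,4S)-2-[(TBS-oxy)methyl]-3,6-dihydroxy-N-methoxy-N-methyl-4-(Teoc-amino)hexanamide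
Product: 14 2-(trimethylsilyl)ethyl N-[(3S,4R,5S)-5-[(TBS-oxy)methyl]-1,4-dihydroxy-6-oxooct-7-en-3-yl]carbamate
Conditions: CH2=CHMgBr (excess), THF, −78 → 0 °C; inverse quench into cold aq. KHSO4; used crude
Reagents that add atoms: vinylmagnesium bromide, C=C[Mg]Br
Why: Weinreb ketone synthesis: the magnesium-chelated tetrahedral adduct should hold until the acidic quench, which prevents over-addition and protonates the released amine so that it cannot add to the vinyl ketone.

Step 10
Reactants: 14 2-(trimethylsilyl)ethyl N-[(3S,4R,5S)-5-[(TBS-oxy)methyl]-1,4-dihydroxy-6-oxooct-7-en-3-yl]carbamate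
Product: 15 2-(trimethylsilyl)ethyl N-[(3S,4R,5R,6R)-5-[(TBS-oxy)methyl]-1,4,6-trihydroxyoct-7-en-3-yl]carbamate
Conditions: Et2BOMe, THF–MeOH, −78 °C; NaBH4; then MeOH, evaporate
Reagents that add atoms: none
Why: Narasaka–Prasad reduction: hydride should add axially to the six-membered boron chelate of the β-hydroxy ketone, in which the C3 chain and C9 are both equatorial, giving the 4,6-syn diol and so setting C6.

Step 11
Reactants: 15 2-(trimethylsilyl)ethyl N-[(3S,4R,5R,6R)-5-[(TBS-oxy)methyl]-1,4,6-trihydroxyoct-7-en-3-yl]carbamate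
Product: 17 2-(trimethylsilyl)ethyl N-[(2R,3S)-2-[(2R,3R)-1-(TBS-oxy)-3-hydroxypent-4-en-2-yl]-5-oxooxolan-3-yl]carbamate, via lactol 16 (not isolated)
Conditions: TEMPO (cat.), PhI(OAc)2, CH2Cl2, rt
Reagents that add atoms: none
Why: Oxoammonium (TEMPO) oxidation is selective for the primary C1 carbinol; the aldehyde should be captured by C4–OH as lactol 16 and oxidised on to the γ-lactone, which brings C1 to the acid level and masks O4.

Step 12
Reactants: 17 2-(trimethylsilyl)ethyl N-[(2R,3S)-2-[(2R,3R)-1-(TBS-oxy)-3-hydroxypent-4-en-2-yl]-5-oxooxolan-3-yl]carbamate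
Product: 18 (3S,4R,5R,6R)-5-[(TBS-oxy)methyl]-4,6-dihydroxy-N-methoxy-N-methyl-3-(Teoc-amino)oct-7-enamide
Conditions: MeNHOMe·HCl, iPrMgCl, THF, −20 °C; used at once
Reagents that add atoms: N,O-dimethylhydroxylamine hydrochloride, CNOC.Cl
Why: Aminolysis of the γ-lactone by ClMgN(OMe)Me (Weinreb amide synthesis) should open the ring and free C4–OH; the hydroxy amide is silylated at once so that it cannot relactonise.

Step 13
Reactants: 18 (3S,4R,5R,6R)-5-[(TBS-oxy)methyl]-4,6-dihydroxy-N-methoxy-N-methyl-3-(Teoc-amino)oct-7-enamide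
Product: 19 (3S,4R,5R,6R)-4,6-bis(TBS-oxy)-5-[(TBS-oxy)methyl]-N-methoxy-N-methyl-3-(Teoc-amino)oct-7-enamide
Conditions: TBSOTf, 2,6-lutidine, CH2Cl2, −78 → 0 °C
Reagents that add atoms: tert-butyldimethylsilyl trifluoromethanesulfonate, CC(C)(C)[Si](C)(C)OS(=O)(=O)C(F)(F)F
Why: Silylation with the silyl triflate and 2,6-lutidine should cap both hindered secondary hydroxyls, and any N-silylated carbamate is hydrolysed on work-up.

Step 14
Reactants: 19 (3S,4R,5R,6R)-4,6-bis(TBS-oxy)-5-[(TBS-oxy)methyl]-N-methoxy-N-methyl-3-(Teoc-amino)oct-7-enamide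
Product: 20 (3S,4R,5R,6R)-4,6-bis(TBS-oxy)-5-(hydroxymethyl)-N-methoxy-N-methyl-3-(Teoc-amino)oct-7-enamide
Conditions: HF·pyridine, pyridine, THF, 0 °C
Reagents that add atoms: none
Why: Selective desilylation: buffered HF·pyridine should cleave the primary silyl ether far faster than the two secondary ones and does not attack the Teoc group.

Step 15
Reactants: 20 (3S,4R,5R,6R)-4,6-bis(TBS-oxy)-5-(hydroxymethyl)-N-methoxy-N-methyl-3-(Teoc-amino)oct-7-enamide
Product: 21 2-(trimethylsilyl)ethyl N-[(5S,6R,7R,8R)-6,8-bis(TBS-oxy)-7-(hydroxymethyl)-3-oxodeca-1,9-dien-5-yl]carbamate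
Conditions: CH2=CHMgBr (excess), THF, −78 → 0 °C; inverse quench into cold aq. KHSO4
Reagents that add atoms: vinylmagnesium bromide, C=C[Mg]Br
Why: Weinreb ketone synthesis as in step 9, the first equivalents of Grignard reagent being consumed by O–H and N–H.

Step 16
Reactants: 21 2-(trimethylsilyl)ethyl N-[(5S,6R,7R,8R)-6,8-bis(TBS-oxy)-7-(hydroxymethyl)-3-oxodeca-1,9-dien-5-yl]carbamate
Product: 22 2-(trimethylsilyl)ethyl N-[(5S,6R,7R,8R)-6,8-bis(TBS-oxy)-7-formyl-3-oxodeca-1,9-dien-5-yl]carbamate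
Conditions: (COCl)2, DMSO, CH2Cl2, −78 °C; Et3N, −78 → −40 °C
Reagents that add atoms: none
Why: Swern oxidation at low temperature should give the aldehyde without β-elimination of a silyloxy group, epimerisation at C5 or over-oxidation of the hemiaminal tautomer.

Step 17
Reactants: 22 2-(trimethylsilyl)ethyl N-[(5S,6R,7R,8R)-6,8-bis(TBS-oxy)-7-formyl-3-oxodeca-1,9-dien-5-yl]carbamate
Product: 23 2-(trimethylsilyl)ethyl N-[(3S,4R,5R,6R,7Z)-4,6-bis(TBS-oxy)-5-formyl-1-oxocyclooct-7-en-3-yl]carbamate (skeleton numbering; NHTeoc, both OTBS and CHO on one face)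
Conditions: second-generation Hoveyda–Grubbs catalyst RuCl2(H2IMes)(=CH-C6H4-2-OiPr) (10 mol %), toluene (0.001 M), 80 °C
Reagents that add atoms: none
Why: Ring-closing metathesis: loss of ethene drives closure, the four contiguous substituted carbons (C3–C6) fold the chain, and the eight-membered ring can only hold the Z alkene.

Step 18
Reactants: 23 2-(trimethylsilyl)ethyl N-[(3S,4R,5R,6R,7Z)-4,6-bis(TBS-oxy)-5-formyl-1-oxocyclooct-7-en-3-yl]carbamate
Product: 25 2-(trimethylsilyl)ethyl N-[(1S,3S,4R,5R,6R)-4,6-bis(TBS-oxy)-1-hydroxy-9-oxobicyclo[3.3.1]non-7-en-3-yl]carbamate (all substituents exo), via Breslow intermediate 24 (not isolated)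
Conditions: 2-(pentafluorophenyl)-6,7-dihydro-5H-pyrrolo[2,1-c][1,2,4]triazol-2-ium tetrafluoroborate (20 mol %), iPr2NEt (20 mol %), toluene (0.005 M), 40 °C
Reagents that add atoms: none
Why: Proposed new method: the triazolylidene adds to the C9 aldehyde of 23 and proton transfer gives Breslow intermediate 24, whose nucleophilic C9 attacks the C1 ketone across the ring before the carbene is expelled, leaving the C1(OH)–C9(=O) ketol; the closest known reaction is the carbene-catalysed intramolecular aldehyde–ketone crossed benzoin that gives tertiary α-ketols in six-membered rings, here extended to a transannular case on an eight-membered ring. The one new bond C1–C9 closes ring A (C1–C2–C3–C4–C5–C9) and ring B (C1–C8–C7–C6–C5–C9) at the same time, each in a 6-exo-trig sense. C1 is the only new stereocentre and is dictated by the bridge: C9 hangs from C5 on the face that also carries the C3, C4 and C6 substituents, so it can reach C1 only from that face and leaves all of them exo. The step needs crossed chemoselectivity, which is secured because only the aldehyde can become the acyl anion equivalent, conjugate (Stetter) addition to C7 would require a four-membered ring, and high dilution disfavours intermolecular benzoin. A weak amine base is used so that silanolate β-elimination and enolate aldol closure from C2 or C5 are slow, while it still opens the hemiaminal tautomer and lets a C5 epimer, which cannot cyclise, drain back through the cis aldehyde. In 25 the ketone sits between a quaternary carbon and a bridgehead, so it cannot enolise and the product is not eroded.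

Step 19
Reactants: 25 2-(trimethylsilyl)ethyl N-[(1S,3S,4R,5R,6R)-4,6-bis(TBS-oxy)-1-hydroxy-9-oxobicyclo[3.3.1]non-7-en-3-yl]carbamate
Product: 26 (1S,3S,4R,5R,6R)-3-amino-1,4,6-trihydroxybicyclo[3.3.1]non-7-en-9-one
Conditions: Bu4NF, AcOH, THF, 0 °C → rt; used crude
Reagents that add atoms: none
Why: Fluoride-induced cleavage: the Teoc group should fragment to ethene, CO2 and Me3SiF and both silyl ethers are cleaved, acetic acid buffering the alkoxides so that the ketol does not rearrange.

Step 20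
Reactants: 27 δ-decalactone (racemic)
Product: 28 6-pentyltetrahydro-2H-pyran-2-ol (lactol)
Conditions: iBu2AlH, CH2Cl2, −78 °C
Reagents that add atoms: none
Why: Half-reduction of the lactone by iBu2AlH at −78 °C should stop at the lactol because the tetrahedral aluminate survives until work-up.

Step 21
Reactants: 28 6-pentyltetrahydro-2H-pyran-2-ol; 29 tert-butyl (triphenylphosphoranylidene)acetate
Product: 30 tert-butyl (E)-7-hydroxydodec-2-enoate
Conditions: toluene, 80 °C
Reagents that add atoms: none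
Why: Wittig olefination of the open hydroxy aldehyde tautomer with the stabilised ylide should give the E enoate.

Step 22
Reactants: 30 tert-butyl (E)-7-hydroxydodec-2-enoate
Product: 31 tert-butyl (E)-7-oxododec-2-enoate
Conditions: Dess–Martin periodinane, CH2Cl2, rt
Reagents that add atoms: none
Why: Dess–Martin oxidation of the secondary alcohol gives the ketone and removes the stereocentre inherited from the racemic lactone.

Step 23
Reactants: 31 tert-butyl (E)-7-oxododec-2-enoate
Product: 32 (E)-7-oxododec-2-enoic acid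
Conditions: CF3CO2H, CH2Cl2, rt
Reagents that add atoms: none
Why: Acidolysis of the tert-butyl ester (loss of isobutene) should free the acid without touching the ketone or the conjugated alkene.

Step 24
Reactants: 26 (1S,3S,4R,5R,6R)-3-amino-1,4,6-trihydroxybicyclo[3.3.1]non-7-en-9-one; 32 (E)-7-oxododec-2-enoic acid
Product: 34 (E)-N-[(1S,3S,4R,5R,6R)-1,4,6-trihydroxy-9-oxobicyclo[3.3.1]non-7-en-3-yl]-7-oxododec-2-enamide, via benzotriazolyl ester 33 (not isolated)
Conditions: EDC·HCl, HOBt, iPr2NEt, DMF, 0 °C → rt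
Reagents that add atoms: none
Why: Carbodiimide/HOBt amide coupling through active ester 33: the primary amine is far more nucleophilic than the secondary and tertiary hydroxyls, so acylation should occur on nitrogen only.

Step 25
Reactants: 34 (E)-N-[(1S,3S,4R,5R,6R)-1,4,6-trihydroxy-9-oxobicyclo[3.3.1]non-7-en-3-yl]-7-oxododec-2-enamide
Product: 35 (E)-N-[(1S,3S,4R,5S,6S,7S,8S)-7,8-epoxy-1,4,6-trihydroxy-9-oxobicyclo[3.3.1]nonan-3-yl]-7-oxododec-2-enamide
Conditions: VO(acac)2 (cat.), tBuOOH (decane), CH2Cl2, 0 °C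
Reagents that add atoms: tert-butyl hydroperoxide, CC(C)(C)OO
Why: Hydroxyl-directed vanadium-catalysed epoxidation: the pseudoaxial C6–OH and the bridgehead C1–OH both lie on the exo face (syn to C9) while ring A shields the endo face and the conjugated amide alkene is no substrate, so oxygen should be delivered to C7=C8 cis to O6 and complete the all-cis array (C7, C8).

**Compound list**

1 | O-benzyl-L-homoserine | c1ccccc1COCC[C@H](N)C(=O)O | starting material
2 | benzyl (S)-4-(benzyloxy)-2-(dibenzylamino)butanoate | c1ccccc1COCC[C@H](N(Cc1ccccc1)Cc1ccccc1)C(=O)OCc1ccccc1 | intermediate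
3 | (S)-4-(benzyloxy)-2-(dibenzylamino)butan-1-ol | c1ccccc1COCC[C@H](N(Cc1ccccc1)Cc1ccccc1)CO | intermediate
4 | (S)-4-(benzyloxy)-2-(dibenzylamino)butanal | c1ccccc1COCC[C@H](N(Cc1ccccc1)Cc1ccccc1)C=O | intermediate
5 | methyl acetate | COC(C)=O | starting material
6 | lithium enolate of methyl acetate (not isolated) | C=C(O[Li])OC | intermediate
7 | methyl (3R,4S)-6-(benzyloxy)-4-(dibenzylamino)-3-hydroxyhexanoate | c1ccccc1COCC[C@H](N(Cc1ccccc1)Cc1ccccc1)[C@H](O)CC(=O)OC | intermediate
8 | dilithio alkoxide enolate of 7 (not isolated) | c1ccccc1COCC[C@H](N(Cc1ccccc1)Cc1ccccc1)[C@H](O[Li])C=C(O[Li])OC | intermediate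
9 | methyl (2S,3R,4S)-6-(benzyloxy)-4-(dibenzylamino)-3-hydroxy-2-(hydroxymethyl)hexanoate | c1ccccc1COCC[C@H](N(Cc1ccccc1)Cc1ccccc1)[C@H](O)[C@H](CO)C(=O)OC | intermediate
10 | methyl (2S,3R,4S)-6-(benzyloxy)-2-[(TBS-oxy)methyl]-4-(dibenzylamino)-3-hydroxyhexanoate | c1ccccc1COCC[C@H](N(Cc1ccccc1)Cc1ccccc1)[C@H](O)[C@H](CO[Si](C)(C)C(C)(C)C)C(=O)OC | intermediate
11 | (2S,3R,4S)-6-(benzyloxy)-2-[(TBS-oxy)methyl]-4-(dibenzylamino)-3-hydroxy-N-methoxy-N-methylhexanamide | c1ccccc1COCC[C@H](N(Cc1ccccc1)Cc1ccccc1)[C@H](O)[C@H](CO[Si](C)(C)C(C)(C)C)C(=O)N(C)OC | intermediate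
12 | (2S,3R,4S)-4-amino-2-[(TBS-oxy)methyl]-3,6-dihydroxy-N-methoxy-N-methylhexanamide (not isolated) | OCC[C@H](N)[C@H](O)[C@H](CO[Si](C)(C)C(C)(C)C)C(=O)N(C)OC | intermediate
13 | (2S,3R,4S)-2-[(TBS-oxy)methyl]-3,6-dihydroxy-N-methoxy-N-methyl-4-(Teoc-amino)hexanamide | OCC[C@H](NC(=O)OCC[Si](C)(C)C)[C@H](O)[C@H](CO[Si](C)(C)C(C)(C)C)C(=O)N(C)OC | intermediate
14 | 2-(trimethylsilyl)ethyl N-[(3S,4R,5S)-5-[(TBS-oxy)methyl]-1,4-dihydroxy-6-oxooct-7-en-3-yl]carbamate | OCC[C@H](NC(=O)OCC[Si](C)(C)C)[C@H](O)[C@H](CO[Si](C)(C)C(C)(C)C)C(=O)C=C | intermediate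
15 | 2-(trimethylsilyl)ethyl N-[(3S,4R,5R,6R)-5-[(TBS-oxy)methyl]-1,4,6-trihydroxyoct-7-en-3-yl]carbamate | OCC[C@H](NC(=O)OCC[Si](C)(C)C)[C@H](O)[C@H](CO[Si](C)(C)C(C)(C)C)[C@H](O)C=C | intermediate
16 | lactol, 2-(trimethylsilyl)ethyl N-[(2R,3S)-2-[(2R,3R)-1-(TBS-oxy)-3-hydroxypent-4-en-2-yl]-5-hydroxyoxolan-3-yl]carbamate, both anomers (not isolated) | OC1C[C@H](NC(=O)OCC[Si](C)(C)C)[C@H](O1)[C@H](CO[Si](C)(C)C(C)(C)C)[C@H](O)C=C | intermediate
17 | 2-(trimethylsilyl)ethyl N-[(2R,3S)-2-[(2R,3R)-1-(TBS-oxy)-3-hydroxypent-4-en-2-yl]-5-oxooxolan-3-yl]carbamate | O=C1C[C@H](NC(=O)OCC[Si](C)(C)C)[C@H](O1)[C@H](CO[Si](C)(C)C(C)(C)C)[C@H](O)C=C | intermediate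
18 | (3S,4R,5R,6R)-5-[(TBS-oxy)methyl]-4,6-dihydroxy-N-methoxy-N-methyl-3-(Teoc-amino)oct-7-enamide | CON(C)C(=O)C[C@H](NC(=O)OCC[Si](C)(C)C)[C@H](O)[C@H](CO[Si](C)(C)C(C)(C)C)[C@H](O)C=C | intermediate
19 | (3S,4R,5R,6R)-4,6-bis(TBS-oxy)-5-[(TBS-oxy)methyl]-N-methoxy-N-methyl-3-(Teoc-amino)oct-7-enamide | CON(C)C(=O)C[C@H](NC(=O)OCC[Si](C)(C)C)[C@H](O[Si](C)(C)C(C)(C)C)[C@H](CO[Si](C)(C)C(C)(C)C)[C@H](O[Si](C)(C)C(C)(C)C)C=C | intermediate
20 | (3S,4R,5R,6R)-4,6-bis(TBS-oxy)-5-(hydroxymethyl)-N-methoxy-N-methyl-3-(Teoc-amino)oct-7-enamide | CON(C)C(=O)C[C@H](NC(=O)OCC[Si](C)(C)C)[C@H](O[Si](C)(C)C(C)(C)C)[C@H](CO)[C@H](O[Si](C)(C)C(C)(C)C)C=C | intermediate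
21 | 2-(trimethylsilyl)ethyl N-[(5S,6R,7R,8R)-6,8-bis(TBS-oxy)-7-(hydroxymethyl)-3-oxodeca-1,9-dien-5-yl]carbamate | C=CC(=O)C[C@H](NC(=O)OCC[Si](C)(C)C)[C@H](O[Si](C)(C)C(C)(C)C)[C@H](CO)[C@H](O[Si](C)(C)C(C)(C)C)C=C | intermediate
22 | 2-(trimethylsilyl)ethyl N-[(5S,6R,7R,8R)-6,8-bis(TBS-oxy)-7-formyl-3-oxodeca-1,9-dien-5-yl]carbamate | C=CC(=O)C[C@H](NC(=O)OCC[Si](C)(C)C)[C@H](O[Si](C)(C)C(C)(C)C)[C@H](C=O)[C@H](O[Si](C)(C)C(C)(C)C)C=C | intermediate
23 | all-cis cyclooctenone aldehyde, 2-(trimethylsilyl)ethyl N-[(3S,4R,5R,6R,7Z)-4,6-bis(TBS-oxy)-5-formyl-1-oxocyclooct-7-en-3-yl]carbamate (skeleton numbering) | C[Si](C)(C)CCOC(=O)N[C@H]1CC(=O)/C=C\[C@@H](O[Si](C)(C)C(C)(C)C)[C@@H](C=O)[C@H]1O[Si](C)(C)C(C)(C)C | intermediate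
24 | Breslow intermediate of 23, C9 enaminol of the triazolylidene (not isolated) | C[Si](C)(C)CCOC(=O)N[C@H]1CC(=O)/C=C\[C@@H](O[Si](C)(C)C(C)(C)C)[C@@H](C(O)=C2N(c4c(F)c(F)c(F)c(F)c4F)N=C3CCCN23)[C@H]1O[Si](C)(C)C(C)(C)C | intermediate
25 | 2-(trimethylsilyl)ethyl N-[(1S,3S,4R,5R,6R)-4,6-bis(TBS-oxy)-1-hydroxy-9-oxobicyclo[3.3.1]non-7-en-3-yl]carbamate | C[Si](C)(C)CCOC(=O)N[C@H]1C[C@@]2(O)C(=O)[C@H]([C@H](O[Si](C)(C)C(C)(C)C)C=C2)[C@H]1O[Si](C)(C)C(C)(C)C | intermediate
26 | (1S,3S,4R,5R,6R)-3-amino-1,4,6-trihydroxybicyclo[3.3.1]non-7-en-9-one | N[C@H]1C[C@@]2(O)C(=O)[C@H]([C@H](O)C=C2)[C@H]1O | intermediate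
27 | δ-decalactone (6-pentyltetrahydro-2H-pyran-2-one, racemic) | CCCCCC1CCCC(=O)O1 | starting material
28 | 6-pentyltetrahydro-2H-pyran-2-ol | CCCCCC1CCCC(O)O1 | intermediate
29 | tert-butyl (triphenylphosphoranylidene)acetate | CC(C)(C)OC(=O)C=P(c1ccccc1)(c1ccccc1)c1ccccc1 | starting material
30 | tert-butyl (E)-7-hydroxydodec-2-enoate | CCCCCC(O)CCC/C=C/C(=O)OC(C)(C)C | intermediate
31 | tert-butyl (E)-7-oxododec-2-enoate | CCCCCC(=O)CCC/C=C/C(=O)OC(C)(C)C | intermediate
32 | (E)-7-oxododec-2-enoic acid | CCCCCC(=O)CCC/C=C/C(=O)O | intermediate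
33 | benzotriazol-1-yl (E)-7-oxododec-2-enoate (not isolated) | CCCCCC(=O)CCC/C=C/C(=O)On1nnc2ccccc12 | intermediate
34 | (E)-N-[(1S,3S,4R,5R,6R)-1,4,6-trihydroxy-9-oxobicyclo[3.3.1]non-7-en-3-yl]-7-oxododec-2-enamide | CCCCCC(=O)CCC/C=C/C(=O)N[C@H]1C[C@@]2(O)C(=O)[C@H]([C@H](O)C=C2)[C@H]1O | intermediate
35 | (E)-N-[(1S,3S,4R,5S,6S,7S,8S)-7,8-epoxy-1,4,6-trihydroxy-9-oxobicyclo[3.3.1]nonan-3-yl]-7-oxododec-2-enamide | CCCCCC(=O)CCC/C=C/C(=O)N[C@H]1C[C@@]2(O)C(=O)[C@H]([C@H](O)[C@@H]3O[C@@H]32)[C@H]1O | target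

**Step count and risks**

Total step count: 25. Longest linear sequence: 21 steps (steps 1–19, 24 and 25, from 1 to 35); the side-chain acid 32 takes 4 steps (20–23).

Steps most likely to fail:

Step 18 (transannular carbene benzoin, the proposed new method). What may go wrong: the aldehyde may stay locked as its N-Teoc hemiaminal, silanolate may be lost by β-elimination from the aldehyde enolate, or enolate-type transannular aldol closure may outrun formation of the acyl anion equivalent. Fallback by known chemistry, setting out from 23: reductive transannular pinacol coupling with SmI2 (THF, −78 °C) joins the C9 aldehyde and the C1 ketone through the same C1–C9 bond and should give the bicyclic 1,9-diol F1. Swern oxidation of its secondary C9 carbinol (the tertiary C1 carbinol cannot be oxidised) then comes back to the route at 25.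

Step 17 (ring-closing metathesis to the eight-membered enone). What may go wrong: slow initiation at the electron-poor vinyl ketone and the hindered allylic silyl ether may let intermolecular cross-metathesis and oligomerisation win over medium-ring closure. Fallback, setting out from 21: Luche reduction (NaBH4, CeCl3·7H2O, MeOH, −78 °C) turns the vinyl ketone into the bis-allylic dienediol F2 (C1 epimers). Metathesis with the second-generation Grubbs catalyst RuCl2(H2IMes)(PCy3)(=CHPh) then closes the ring between two electron-richer allylic alkenes to give cyclooctenediol F3. Twofold Swern oxidation of its C1 and C9 carbinols comes back to the route at 23.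

Step 25 (late hydroxyl-directed epoxidation). What may go wrong: oxidation of the secondary allylic C6 carbinol to the enone, or oxidative attack on the ketol, may compete with oxygen transfer to C7=C8 on the fully deprotected substrate. Fallback, setting out from 25: epoxidation with mCPBA (NaHCO3, CH2Cl2, 0 °C), directed by hydrogen bonding to the pseudo-equatorial bridgehead C1–OH, gives the silyl-protected epoxy ketol F4. Bu4NF/AcOH then gives the epoxy amino triol F5, and the carbodiimide coupling of step 24 with acid 32 comes back to the route at 35.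

Further compounds
F1 | step 18 | 2-(trimethylsilyl)ethyl N-[(1S,3S,4R,5R,6R)-4,6-bis(TBS-oxy)-1,9-dihydroxybicyclo[3.3.1]non-7-en-3-yl]carbamate (C9 carbinol, either epimer) | C[Si](C)(C)CCOC(=O)N[C@H]1C[C@@]2(O)C(O)[C@H]([C@H](O[Si](C)(C)C(C)(C)C)C=C2)[C@H]1O[Si](C)(C)C(C)(C)C
F2 | step 17 | 2-(trimethylsilyl)ethyl N-[(5S,6R,7R,8R)-6,8-bis(TBS-oxy)-3-hydroxy-7-(hydroxymethyl)deca-1,9-dien-5-yl]carbamate (C3 carbinol epimers) | C=CC(O)C[C@H](NC(=O)OCC[Si](C)(C)C)[C@H](O[Si](C)(C)C(C)(C)C)[C@H](CO)[C@H](O[Si](C)(C)C(C)(C)C)C=C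
F3 | step 17 | 2-(trimethylsilyl)ethyl N-[(3S,4R,5R,6R,7Z)-4,6-bis(TBS-oxy)-1-hydroxy-5-(hydroxymethyl)cyclooct-7-en-3-yl]carbamate (skeleton numbering, C1 epimers) | OC1/C=C\[C@@H](O[Si](C)(C)C(C)(C)C)[C@@H](CO)[C@@H](O[Si](C)(C)C(C)(C)C)[C@@H](NC(=O)OCC[Si](C)(C)C)C1
F4 | step 25 | 2-(trimethylsilyl)ethyl N-[4,6-bis(TBS-oxy)-7,8-epoxy-1-hydroxy-9-oxobicyclo[3.3.1]nonan-3-yl]carbamate (all substituents and epoxide exo) | C[Si](C)(C)CCOC(=O)N[C@H]1C[C@@]2(O)C(=O)[C@H]([C@H](O[Si](C)(C)C(C)(C)C)[C@@H]3O[C@@H]32)[C@H]1O[Si](C)(C)C(C)(C)C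
F5 | step 25 | (1S,3S,4R,5S,6S,7S,8S)-3-amino-7,8-epoxy-1,4,6-trihydroxybicyclo[3.3.1]nonan-9-one | N[C@H]1C[C@@]2(O)C(=O)[C@H]([C@H](O)[C@@H]3O[C@@H]32)[C@H]1O
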